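**Plan**

- Retrosynthesis: ring C is cut at O1–C2 and at the C3–OH bond (oxidative chalcone cyclisation), then at the C2–C3 bond (aldol condensation). This leaves a ring A acetophenone and a ring B aldehyde.
- Ring A: the C8–C(CH3)2 bond is traced to a 4-O-prenyl ether of 2,4,6-trihydroxyacetophenone through an aromatic Claisen rearrangement. The symmetry of that ether makes the ortho position unambiguous.
- Ring B: C2'–C3' and C6'–C1' are cut together. The enabling feature is the contiguous C3'-OH / C4'-OH / C5'-prenyl array on ring B: it maps onto the ring oxygen, a 3-siloxy group and a 4-prenyl group of a furan, and C1'–C2' with the future C2 carbon comes from methyl propiolate.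
- Forward order: furan, then ring B by cycloaddition and bridge opening, then the aldehyde; ring A is bought and reverse-prenylated; the chalcone joins the halves; ring C closes last.
- Stereochemistry: the target has no stereocentre and no stereogenic double bond, so nothing has to be set.

Key step: step 4

Remark: 3,4-dibromofuran, prenyl bromide, methyl propiolate and 2,4,6-trihydroxyacetophenone are taken as purchasable. The stereocentres of the transient bicyclic adduct, the Claisen dienone, the aldol and the dihydroflavonol are racemic and are all erased.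

**Route**

Step 1
Reactants: 1 3,4-dibromofuran; 2 prenyl bromide (1-bromo-3-methylbut-2-ene)
Product: 5 3-bromo-4-(3-methylbut-2-en-1-yl)furan, via (4-bromofuran-3-yl)lithium 3 (not isolated), via (4-bromofuran-3-yl)copper 4 (not isolated)
Conditions: n-BuLi (1.0 equiv), Et2O, −78 °C; CuBr·SMe2, −78 → −40 °C; then 2, −40 → 0 °C
Reagents that add atoms: none
Why: Bromine–lithium exchange is fast at −78 °C and stops at the monolithio stage, and after transmetalation the furylcopper attacks the unhindered primary carbon of prenyl bromide (copper-mediated SN2 allylation), which gives the linear prenyl group and keeps the second bromide for step 2.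

Step 2
Reactants: 5 3-bromo-4-(3-methylbut-2-en-1-yl)furan
Product: 8 4-(3-methylbut-2-en-1-yl)furan-3(2H)-one, via [4-(3-methylbut-2-en-1-yl)furan-3-yl]lithium 6 (not isolated), via lithium furyltrimethoxyborate 7 (not isolated)
Conditions: n-BuLi, THF, −78 °C; B(OMe)3, −78 → 0 °C; then AcOH, H2O2 (30% aq.), 0 °C
Reagents that add atoms: hydrogen peroxide, OO
Why: A second bromine–lithium exchange, trapping with B(OMe)3 and peroxide oxidation of the furyl boronate (1,2-shift from boron to oxygen) give the furan-3-ol, which rests as its keto tautomer 8; the weakly acidic medium spares the prenyl alkene and suppresses base-induced self-aldol of the furanone.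

Step 3
Reactants: 8 4-(3-methylbut-2-en-1-yl)furan-3(2H)-one
Product: 9 triisopropyl{[4-(3-methylbut-2-en-1-yl)furan-3-yl]oxy}silane
Conditions: TIPSOTf, Et3N, CH2Cl2, 0 °C (crude 8 used at once)
Reagents that add atoms: triisopropylsilyl triflate, CC(C)[Si](C(C)C)(C(C)C)OS(=O)(=O)C(F)(F)F
Why: Soft enolisation with Et3N and O-silylation by TIPSOTf (silyl enol ether formation) go to oxygen because the furan aromaticity is regained, and the bulky silyl group makes the electron-rich diene stable enough to handle.

Step 4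
Reactants: 9 triisopropyl{[4-(3-methylbut-2-en-1-yl)furan-3-yl]oxy}silane; 10 methyl propiolate
Product: 12 methyl 3-hydroxy-5-(3-methylbut-2-en-1-yl)-4-[(triisopropylsilyl)oxy]benzoate, via oxanorbornadiene adduct 11 (not isolated)
Conditions: 10 (3 equiv), toluene, 90 °C, sealed tube; then CSA (5 mol%), CH2Cl2, 0 °C
Reagents that add atoms: none
Why: The siloxyfuran reacts as an electron-rich diene in a normal-demand [4+2] cycloaddition: its C2, the beta carbon of the silyl enol ether and alpha to the ring oxygen, bonds to the electrophilic beta carbon of methyl propiolate and C5 bonds to the ester-bearing carbon, giving oxanorbornadiene 11. Acid then ionises the bridge C–O bond at bridgehead C1 of 11 (next to the prenyl-bearing carbon), because only that cation is conjugated through C6=C5 with the siloxy oxygen, and loss of the proton from bridgehead C4, which keeps the oxygen, aromatises the ring. The closest known reactions are the Diels–Alder additions of 3-alkoxy- and 3-siloxyfurans to alkynoates and the acid-induced isomerisation of 7-oxanorbornadienes to phenols. Ring B is closed by this intermolecular [4+2] cycloaddition across the two furan alpha carbons, which forms C2'–C3' and C6'–C1', and the six-membered carbocycle is released from the bicycle by the bridge opening. No stereocentre remains in 12, since the two bridgehead centres of racemic 11 are erased on aromatisation. Two regioselectivities are needed, the orientation of the cycloaddition and the direction of bridge opening, and the siloxy group dictates both; TIPS is chosen over a smaller silyl group so that the enol ether survives until the bridge has opened.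

Step 5
Reactants: 12 methyl 3-hydroxy-5-(3-methylbut-2-en-1-yl)-4-[(triisopropylsilyl)oxy]benzoate
Product: 13 methyl 3,4-dihydroxy-5-(3-methylbut-2-en-1-yl)benzoate
Conditions: Bu4NF, AcOH, THF, 0 °C
Reagents that add atoms: none
Why: Fluoride cleaves the aryl Si–O bond (desilylation) and the acetic acid buffer keeps the liberated catechol protonated and the methyl ester untouched.

Step 6
Reactants: 13 methyl 3,4-dihydroxy-5-(3-methylbut-2-en-1-yl)benzoate
Product: 14 methyl 3,4-bis(methoxymethoxy)-5-(3-methylbut-2-en-1-yl)benzoate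
Conditions: MOMCl, iPr2NEt, CH2Cl2, 0 °C → rt
Reagents that add atoms: chloromethyl methyl ether, COCCl
Why: O-Alkylation of both phenols with MOMCl and amine base (acetal ether protection) installs groups that tolerate hydride, hydroxide and alkaline peroxide and leave under the mild acid of the last step.

Step 7
Reactants: 14 methyl 3,4-bis(methoxymethoxy)-5-(3-methylbut-2-en-1-yl)benzoate
Product: 15 [3,4-bis(methoxymethoxy)-5-(3-methylbut-2-en-1-yl)phenyl]methanol
Conditions: LiAlH4, THF, 0 °C
Reagents that add atoms: none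
Why: LiAlH4 reduces the methyl ester to the primary alcohol (hydride reduction) while the MOM ethers and the isolated alkene are inert.

Step 8
Reactants: 15 [3,4-bis(methoxymethoxy)-5-(3-methylbut-2-en-1-yl)phenyl]methanol
Product: 16 3,4-bis(methoxymethoxy)-5-(3-methylbut-2-en-1-yl)benzaldehyde
Conditions: MnO2, CH2Cl2, rt
Reagents that add atoms: none
Why: MnO2 oxidises the benzylic alcohol selectively to the aldehyde (heterogeneous benzylic oxidation) without over-oxidation or attack on the prenyl group.

Step 9
Reactants: 17 1-(2,4,6-trihydroxyphenyl)ethan-1-one; 2 prenyl bromide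
Product: 18 1-{2,6-dihydroxy-4-[(3-methylbut-2-en-1-yl)oxy]phenyl}ethan-1-one
Conditions: K2CO3 (1.0 equiv), acetone, reflux
Reagents that add atoms: none
Why: The 4-hydroxyl is the most acidic and the only one not held in a hydrogen bond to the acetyl group, so one equivalent of mild base and prenyl bromide alkylates it selectively on oxygen (Williamson ether synthesis).

Step 10
Reactants: 18 1-{2,6-dihydroxy-4-[(3-methylbut-2-en-1-yl)oxy]phenyl}ethan-1-one
Product: 20 1-[2,4,6-trihydroxy-3-(2-methylbut-3-en-2-yl)phenyl]ethan-1-one, via ortho-dienone 19 (not isolated)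
Conditions: PhNEt2, 190 °C (microwave), argon
Reagents that add atoms: none
Why: Aromatic Claisen rearrangement: the [3,3] shift carries the allyl unit with inversion of its termini to an ortho carbon, giving the 1,1-dimethylallyl group after enolisation of the dienone, and since the two ortho positions of 18 are equivalent by symmetry only one product can form.

Step 11
Reactants: 20 1-[2,4,6-trihydroxy-3-(2-methylbut-3-en-2-yl)phenyl]ethan-1-one
Product: 21 1-[2-hydroxy-4,6-bis(methoxymethoxy)-3-(2-methylbut-3-en-2-yl)phenyl]ethan-1-one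
Conditions: MOMCl (2.2 equiv), iPr2NEt, CH2Cl2, 0 °C
Reagents that add atoms: chloromethyl methyl ether, COCCl
Why: MOM ether formation should occur first at the non-chelated 4-hydroxyl and then at the chelated 6-hydroxyl flanked by hydrogen, while the 2-hydroxyl, wedged between the acetyl group and the quaternary carbon, stays free as the future ring oxygen O1.

Step 12
Reactants: 21 1-[2-hydroxy-4,6-bis(methoxymethoxy)-3-(2-methylbut-3-en-2-yl)phenyl]ethan-1-one; 16 3,4-bis(methoxymethoxy)-5-(3-methylbut-2-en-1-yl)benzaldehyde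
Product: 23 (E)-3-[3,4-bis(methoxymethoxy)-5-(3-methylbut-2-en-1-yl)phenyl]-1-[2-hydroxy-4,6-bis(methoxymethoxy)-3-(2-methylbut-3-en-2-yl)phenyl]prop-2-en-1-one, via aldol adduct 22 (not isolated)
Conditions: KOH, EtOH–H2O, rt
Reagents that add atoms: none
Why: Claisen–Schmidt condensation: the ketone enolate adds to the non-enolisable aldehyde and E1cB dehydration of the aldol gives the conjugated E-enone, all protecting groups being stable to hydroxide.

Step 13
Reactants: 23 the (E)-chalcone of step 12
Product: 25 2-[3,4-bis(methoxymethoxy)-5-(3-methylbut-2-en-1-yl)phenyl]-3-hydroxy-5,7-bis(methoxymethoxy)-8-(2-methylbut-3-en-2-yl)-4H-chromen-4-one, via trans-dihydroflavonol 24 (not isolated)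
Conditions: H2O2 (30% aq.), NaOH, MeOH, 0 °C → rt
Reagents that add atoms: hydrogen peroxide, OO
Why: Algar–Flynn–Oyamada reaction: hydroperoxide oxygenates the enone, the 2'-phenoxide closes ring C by 6-endo attack at the benzylic carbon to give trans-dihydroflavonol 24, and further oxidation under the same conditions gives the flavonol; nucleophilic peroxide does not touch the isolated alkenes, and the stereocentres of 24 are erased.

Step 14
Reactants: 25 the tetrakis(methoxymethyl) flavonol of step 13
Product: 26 2-[3,4-dihydroxy-5-(3-methylbut-2-en-1-yl)phenyl]-3,5,7-trihydroxy-8-(2-methylbut-3-en-2-yl)-4H-chromen-4-one (CNP0196880.0)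
Conditions: HCl (3 M aq.), MeOH, 40 °C
Reagents that add atoms: none
Why: Acid-catalysed acetal exchange with methanol removes all four MOM groups (MOM ether cleavage) under conditions mild enough that the two allyl-type side chains should not cyclise onto their neighbouring phenols.

**Compound list**

1 | 3,4-dibromofuran | Brc1cocc1Br | starting material
2 | prenyl bromide (1-bromo-3-methylbut-2-ene) | CC(C)=CCBr | starting material
3 | (4-bromofuran-3-yl)lithium | [Li]c1cocc1Br | intermediate (not isolated)
4 | (4-bromofuran-3-yl)copper | [Cu]c1cocc1Br | intermediate (not isolated)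
5 | 3-bromo-4-(3-methylbut-2-en-1-yl)furan | CC(C)=CCc1cocc1Br | intermediate
6 | [4-(3-methylbut-2-en-1-yl)furan-3-yl]lithium | [Li]c1cocc1CC=C(C)C | intermediate (not isolated)
7 | lithium trimethoxy[4-(3-methylbut-2-en-1-yl)furan-3-yl]borate | [Li+].CO[B-](OC)(OC)c1cocc1CC=C(C)C | intermediate (not isolated)
8 | 4-(3-methylbut-2-en-1-yl)furan-3(2H)-one | O=C1COC=C1CC=C(C)C | intermediate
9 | triisopropyl{[4-(3-methylbut-2-en-1-yl)furan-3-yl]oxy}silane | CC(C)=CCc1cocc1O[Si](C(C)C)(C(C)C)C(C)C | intermediate
10 | methyl propiolate | C#CC(=O)OC | starting material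
11 | methyl 6-(3-methylbut-2-en-1-yl)-5-[(triisopropylsilyl)oxy]-7-oxabicyclo[2.2.1]hepta-2,5-diene-2-carboxylate (racemic) | COC(=O)C1=CC2OC1C(CC=C(C)C)=C2O[Si](C(C)C)(C(C)C)C(C)C | intermediate (not isolated)
12 | methyl 3-hydroxy-5-(3-methylbut-2-en-1-yl)-4-[(triisopropylsilyl)oxy]benzoate | COC(=O)c1cc(O)c(O[Si](C(C)C)(C(C)C)C(C)C)c(CC=C(C)C)c1 | intermediate
13 | methyl 3,4-dihydroxy-5-(3-methylbut-2-en-1-yl)benzoate | COC(=O)c1cc(O)c(O)c(CC=C(C)C)c1 | intermediate
14 | methyl 3,4-bis(methoxymethoxy)-5-(3-methylbut-2-en-1-yl)benzoate | COCOc1cc(C(=O)OC)cc(CC=C(C)C)c1OCOC | intermediate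
15 | [3,4-bis(methoxymethoxy)-5-(3-methylbut-2-en-1-yl)phenyl]methanol | COCOc1cc(CO)cc(CC=C(C)C)c1OCOC | intermediate
16 | 3,4-bis(methoxymethoxy)-5-(3-methylbut-2-en-1-yl)benzaldehyde | COCOc1cc(C=O)cc(CC=C(C)C)c1OCOC | intermediate
17 | 1-(2,4,6-trihydroxyphenyl)ethan-1-one | CC(=O)c1c(O)cc(O)cc1O | starting material
18 | 1-{2,6-dihydroxy-4-[(3-methylbut-2-en-1-yl)oxy]phenyl}ethan-1-one | CC(=O)c1c(O)cc(OCC=C(C)C)cc1O | intermediate
19 | 4-acetyl-3,5-dihydroxy-6-(2-methylbut-3-en-2-yl)cyclohexa-2,4-dien-1-one (racemic) | CC(=O)C1=C(O)C(C(C)(C)C=C)C(=O)C=C1O | intermediate (not isolated)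
20 | 1-[2,4,6-trihydroxy-3-(2-methylbut-3-en-2-yl)phenyl]ethan-1-one | CC(=O)c1c(O)cc(O)c(C(C)(C)C=C)c1O | intermediate
21 | 1-[2-hydroxy-4,6-bis(methoxymethoxy)-3-(2-methylbut-3-en-2-yl)phenyl]ethan-1-one | CC(=O)c1c(O)c(C(C)(C)C=C)c(OCOC)cc1OCOC | intermediate
22 | 3-[3,4-bis(methoxymethoxy)-5-(3-methylbut-2-en-1-yl)phenyl]-3-hydroxy-1-[2-hydroxy-4,6-bis(methoxymethoxy)-3-(2-methylbut-3-en-2-yl)phenyl]propan-1-one (racemic) | O=C(CC(O)c1cc(OCOC)c(OCOC)c(CC=C(C)C)c1)c1c(O)c(C(C)(C)C=C)c(OCOC)cc1OCOC | intermediate (not isolated)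
23 | (E)-3-[3,4-bis(methoxymethoxy)-5-(3-methylbut-2-en-1-yl)phenyl]-1-[2-hydroxy-4,6-bis(methoxymethoxy)-3-(2-methylbut-3-en-2-yl)phenyl]prop-2-en-1-one | O=C(/C=C/c1cc(OCOC)c(OCOC)c(CC=C(C)C)c1)c1c(O)c(C(C)(C)C=C)c(OCOC)cc1OCOC | intermediate
24 | trans-2-[3,4-bis(methoxymethoxy)-5-(3-methylbut-2-en-1-yl)phenyl]-3-hydroxy-5,7-bis(methoxymethoxy)-8-(2-methylbut-3-en-2-yl)-2,3-dihydro-4H-chromen-4-one (racemic; the 2R,3R enantiomer is drawn) | O=C1c2c(OCOC)cc(OCOC)c(C(C)(C)C=C)c2O[C@H](c2cc(OCOC)c(OCOC)c(CC=C(C)C)c2)[C@H]1O | intermediate (not isolated)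
25 | 2-[3,4-bis(methoxymethoxy)-5-(3-methylbut-2-en-1-yl)phenyl]-3-hydroxy-5,7-bis(methoxymethoxy)-8-(2-methylbut-3-en-2-yl)-4H-chromen-4-one | C=CC(C)(C)c1c(OCOC)cc(OCOC)c2c(=O)c(O)c(-c3cc(OCOC)c(OCOC)c(CC=C(C)C)c3)oc12 | intermediate
26 | 2-[3,4-dihydroxy-5-(3-methylbut-2-en-1-yl)phenyl]-3,5,7-trihydroxy-8-(2-methylbut-3-en-2-yl)-4H-chromen-4-one | C=CC(C)(C)c1c(O)cc(O)c2c(=O)c(O)c(-c3cc(O)c(O)c(CC=C(C)C)c3)oc12 | target

**Summary**

Total step count: 14. Longest linear sequence: 11 steps (steps 1 to 8, then 12 to 14); the ring A branch (steps 9 to 11) joins at step 12.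

**Steps most likely to fail**

1. Step 4. The cycloaddition may run with the reverse orientation, or so slowly that the acid-sensitive furan decomposes first, or the bridge may open in the wrong direction. Fallback: ring B is assembled by cross-coupling instead. It sets out from prenyl bromide 2, which is stannylated with Bu3SnLi (THF, −78 °C) to tributyl(3-methylbut-2-en-1-yl)stannane F1. Commercial 3-bromo-4,5-dihydroxybenzaldehyde F2 is protected (MOMCl, iPr2NEt, CH2Cl2) as 3-bromo-4,5-bis(methoxymethoxy)benzaldehyde F3. Stille coupling of F3 with F1 (Pd(PPh3)4, DMF, 90 °C) should give aldehyde 16, where the route is rejoined; steps 1 to 8 are then not needed.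

2. Step 2. The 2-unsubstituted furanone may condense with itself or be over-oxidised during the peroxide treatment and work-up, before it can be silylated. Fallback: the free furanone is avoided. From bromofuran 5, the lithio compound 6 (n-BuLi, THF, −78 °C) is oxygenated with t-BuOOLi (made from t-BuOOH and n-BuLi; electrophilic oxygenation of an organolithium) to lithium 4-(3-methylbut-2-en-1-yl)furan-3-olate F4. F4 is silylated in the same flask with TIPSOTf to give siloxyfuran 9, where the route is rejoined.

3. Step 13. Under alkaline peroxide the phenoxide may close in the 5-exo sense to an aurone, a diversion favoured by the 6'-alkoxy group, or the flavonol may be degraded by excess peroxide. Fallback: ring C is built at the flavone level and C3 is hydroxylated afterwards. It sets out from ester 14 and ketone 21. Crossed Claisen condensation of the ketone dianion with the ester (LiN(SiMe3)2, THF, −78 °C → rt; the ester variant of the Baker–Venkataraman diketone synthesis) gives 1-[3,4-bis(methoxymethoxy)-5-(3-methylbut-2-en-1-yl)phenyl]-3-[2-hydroxy-4,6-bis(methoxymethoxy)-3-(2-methylbut-3-en-2-yl)phenyl]propane-1,3-dione F5. Cyclodehydration (NaOAc, AcOH, 90 °C) gives 2-[3,4-bis(methoxymethoxy)-5-(3-methylbut-2-en-1-yl)phenyl]-5,7-bis(methoxymethoxy)-8-(2-methylbut-3-en-2-yl)-4H-chromen-4-one F6. Deprotonation at C3 (LiN(iPr)2, THF, −78 °C) gives the 3-lithioflavone F7, B(OMe)3 converts it into the lithium 3-flavonyltrimethoxyborate F8, and oxidation with H2O2 and AcOH gives flavonol 25, where the route is rejoined.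

**Further compounds**

F1 | step 4 | tributyl(3-methylbut-2-en-1-yl)stannane | CC(C)=CC[Sn](CCCC)(CCCC)CCCC
F2 | step 4 | 3-bromo-4,5-dihydroxybenzaldehyde | O=Cc1cc(O)c(O)c(Br)c1
F3 | step 4 | 3-bromo-4,5-bis(methoxymethoxy)benzaldehyde | COCOc1cc(C=O)cc(Br)c1OCOC
F4 | step 2 | lithium 4-(3-methylbut-2-en-1-yl)furan-3-olate | [Li+].[O-]c1cocc1CC=C(C)C
F5 | step 13 | 1-[3,4-bis(methoxymethoxy)-5-(3-methylbut-2-en-1-yl)phenyl]-3-[2-hydroxy-4,6-bis(methoxymethoxy)-3-(2-methylbut-3-en-2-yl)phenyl]propane-1,3-dione | COCOc1cc(C(=O)CC(=O)c2c(O)c(C(C)(C)C=C)c(OCOC)cc2OCOC)cc(CC=C(C)C)c1OCOC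
F6 | step 13 | 2-[3,4-bis(methoxymethoxy)-5-(3-methylbut-2-en-1-yl)phenyl]-5,7-bis(methoxymethoxy)-8-(2-methylbut-3-en-2-yl)-4H-chromen-4-one | C=CC(C)(C)c1c(OCOC)cc(OCOC)c2c(=O)cc(-c3cc(OCOC)c(OCOC)c(CC=C(C)C)c3)oc12
F7 | step 13 | {2-[3,4-bis(methoxymethoxy)-5-(3-methylbut-2-en-1-yl)phenyl]-5,7-bis(methoxymethoxy)-8-(2-methylbut-3-en-2-yl)-4-oxo-4H-chromen-3-yl}lithium | C=CC(C)(C)c1c(OCOC)cc(OCOC)c2c(=O)c([Li])c(-c3cc(OCOC)c(OCOC)c(CC=C(C)C)c3)oc12
F8 | step 13 | lithium {2-[3,4-bis(methoxymethoxy)-5-(3-methylbut-2-en-1-yl)phenyl]-5,7-bis(methoxymethoxy)-8-(2-methylbut-3-en-2-yl)-4-oxo-4H-chromen-3-yl}trimethoxyborate | [Li+].CO[B-](OC)(OC)c1c(-c2cc(OCOC)c(OCOC)c(CC=C(C)C)c2)oc2c(C(C)(C)C=C)c(OCOC)cc(OCOC)c2c1=O
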